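**Retrosynthetic overview**
1. Target ⇐ acid deprotection ⇐ γ-hydroxy enone, made by E1cB opening of the C3–C4 oxirane of a keto syn-bis-epoxide. C2–H is lost, C2=C3 forms and C4–OH is released.
2. syn-Bis-epoxide ⇐ one molecule of O2: singlet-oxygen [4+2] across C3/C6 of a 1,3-cyclohexadiene, then Co(TPP) rearrangement. The oxirane O and the C4–O come from the same O2, so they are syn.
3. cis-Cyclohexadienol ⇐ rhodium-catalysed exo-heptenylation with β-oxygen elimination on a 7-oxanorbornadiene. Its two stereocentres only steer O2 and are erased later.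
4. 7-Oxanorbornadiene ⇐ auxiliary-controlled Diels–Alder reaction of a 3-substituted furan (side chain by cross-metathesis) with an N-propioloyl oxazolidinone.
5. Ring order: the carbocycle forms first, as an oxa-bridged bicycle whose bridge is then cut. Next comes the dioxa bridge, then both oxiranes together. The C3–C4 oxirane is sacrificed and the C5–C6 oxirane stays.

Convention: core carbons are numbered as in the target (C1 ring C=O, C2 heptenyl-bearing, C3 CH2O-bearing, C4 carbinol CH, C5 oxirane CH, C6 oxirane C with the side chain). "tBu side chain" means (E)-CH2CH=C(CH3)CO2tBu.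
Assumption: the (S)-benzyl auxiliary gives the (1R,4R)-bicycle 9 as the major, chromatographically separable diastereomer. If it turns out to be the minor one, the (R)-auxiliary is used and nothing else changes.

**Step 1**
Reactants: 1 furan-3-boronic acid; 2 allyl bromide
Product: 3 3-allylfuran
Conditions: Pd(PPh3)4 (3 mol %), K2CO3, THF/H2O, 60 °C
Reagents that add atoms: none
Why: Suzuki–Miyaura allylation, in which zerovalent palladium ionises allyl bromide to a π-allyl complex that couples with the furylboronate at carbon; no stereocentre is formed.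

**Step 2**
Reactants: 3 3-allylfuran; 4 tert-butyl methacrylate
Product: 5 tert-butyl (E)-4-(furan-3-yl)-2-methylbut-2-enoate
Conditions: second-generation Hoveyda–Grubbs catalyst (3 mol %), 4 (4 equiv), CH2Cl2, 40 °C
Reagents that add atoms: none
Why: Olefin cross-metathesis of a terminal alkene with a methacrylate that barely homodimerises gives the cross product, and thermodynamic control delivers the E-trisubstituted enoate.

**Step 3**
Reactants: 6 propiolic acid; 7 (S)-4-benzyl-1,3-oxazolidin-2-one
Product: 8 (S)-4-benzyl-3-propioloyl-1,3-oxazolidin-2-one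
Conditions: DCC, DMAP (5 mol %), CH2Cl2, −10 °C → rt
Reagents that add atoms: none
Why: Steglich-type carbodiimide N-acylation of the oxazolidinone; the stereocentre of the auxiliary is not touched.

**Step 4**
Reactants: 5 tert-butyl (E)-4-(furan-3-yl)-2-methylbut-2-enoate; 8 (S)-4-benzyl-3-propioloyl-1,3-oxazolidin-2-one
Product: 9 (S)-4-benzyl-3-{[(1R,4R)-5-(tBu side chain)-7-oxabicyclo[2.2.1]hepta-2,5-dien-2-yl]carbonyl}-1,3-oxazolidin-2-one
Conditions: Cu(OTf)2 (10 mol %), 4 Å MS, CH2Cl2, −40 °C; chromatography
Reagents that add atoms: none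
Why: Lewis-acid-promoted Diels–Alder reaction in which divalent copper chelates the imide, the nucleophilic C2 of the 3-alkylfuran bonds to the unsubstituted alkyne terminus ("para" regiochemistry), and the benzyl group blocks one face so that both bridgeheads are set as 1R,4R (bicycle numbering), the minor diastereomer being removed by chromatography.

**Step 5**
Reactants: 9 oxanorbornadiene imide; 10 (E)-hept-1-enylboronic acid
Product: 11 (1R,2R)-2-[(E)-hept-1-enyl]-3-[(S)-4-benzyl-2-oxooxazolidine-3-carbonyl]-6-(tBu side chain)cyclohexa-3,5-dien-1-ol (OH cis to heptenyl)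
Conditions: [Rh(cod)(OH)]2 (2.5 mol %), THF/H2O (10:1), 0 °C → rt; cold buffered work-up
Reagents that add atoms: none
Why: Rhodium-catalysed conjugate alkenylation with β-oxygen elimination (alkylative ring opening of an oxabicyclic alkene), in which the alkenylrhodium adds to the strained acceptor alkene from the exo face, syn to the oxygen bridge, which sets C2, and the rhodium enolate expels the bridge oxygen from core C4, so the other bridgehead C–O bond survives as the C1 carbinol cis to the heptenyl group.

**Step 6**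
Reactants: 11 imide dienol
Product: 12 (1R,2R)-2-[(E)-hept-1-enyl]-3-(hydroxymethyl)-6-(tBu side chain)cyclohexa-3,5-dien-1-ol
Conditions: LiBH4, H2O (1 equiv), Et2O/THF, 0 °C
Reagents that add atoms: none
Why: Reductive cleavage of an N-acyl oxazolidinone by borohydride gives the primary allylic alcohol and returns the auxiliary, the hindered tert-butyl enoate is not attacked, and no stereocentre changes.

**Step 7**
Reactants: 12 dienediol
Product: 13 (1R,2R)-3-(tert-butyldimethylsilyloxymethyl)-2-[(E)-hept-1-enyl]-6-(tBu side chain)cyclohexa-3,5-dien-1-ol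
Conditions: TBSCl (1.05 equiv), imidazole, CH2Cl2, −20 °C
Reagents that add atoms: tert-butyldimethylsilyl chloride, CC(C)(C)[Si](C)(C)Cl
Why: Chemoselective silylation of the unhindered primary alcohol over the flanked secondary C1 carbinol, which must stay free for step 9.

**Step 8 (key step)**
Reactants: 13 TBS dienol
Product: 15 (1R,2S,3S,4S,5R,6S)-3,4:5,6-diepoxycyclohexan-1-ol bearing 2-heptenyl 3-CH2OTBS 6-(tBu side chain), via endoperoxide 14 (not isolated)
Conditions: O2, H2TPP (meso-tetraphenylporphyrin, 0.5 mol %), white LED, CH2Cl2, −78 °C; Ar purge; Co(TPP) (5 mol %), −78 → 0 °C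
Reagents that add atoms: dioxygen, O=O
Why: Singlet-oxygen [4+2] photooxygenation followed by cobalt-porphyrin-catalysed endoperoxide-to-bis-epoxide rearrangement, in which O2 adds suprafacially to the diene face opposite to the cis OH and heptenyl groups and O–O homolysis by divalent cobalt lets each oxygen close onto its neighbouring alkene carbon with retention of face (there is no bridgehead H, so no Kornblum–DeLaMare escape), setting C3, C4, C5 and C6 at once with all C–O bonds syn.

**Step 9**
Reactants: 15 syn-bis-epoxide alcohol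
Product: 17 (4R,5R,6R)-TBS ether tert-butyl ester of the target, via keto bis-epoxide 16 (not isolated)
Conditions: DMP, pyridine, CH2Cl2, 0 °C; then Et3N (0.5 equiv), 0 °C
Reagents that add atoms: none
Why: Dess–Martin oxidation then E1cB isomerisation of a β,γ-epoxy ketone to a γ-hydroxy enone, in which the doubly activated C2–H is removed and the C3–O bond breaks, erasing the C1, C2 and C3 stereocentres and leaving C4–OH syn to the untouched C5–C6 oxirane.

**Step 10**
Reactants: 17 protected target
Product: 18 target, (E)-4-[(1R,5R,6R)-3-[(E)-hept-1-enyl]-5-hydroxy-4-(hydroxymethyl)-2-oxo-7-oxabicyclo[4.1.0]hept-3-en-1-yl]-2-methylbut-2-enoic acid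
Conditions: TFA/CH2Cl2/H2O (10:10:1), 0 °C → rt; NaHCO3 wash, re-acidify
Reagents that add atoms: none
Why: Acidolysis cleaves the tert-butyl ester (loss of isobutene) and the primary TBS ether in one operation, while the keto-deactivated oxirane and the three stereocentres are not affected.

**Compound list**
1 | furan-3-boronic acid | OB(O)c1ccoc1 | starting material
2 | allyl bromide | C=CCBr | starting material
3 | 3-allylfuran | C=CCc1ccoc1 | intermediate
4 | tert-butyl methacrylate | C=C(C)C(=O)OC(C)(C)C | starting material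
5 | tert-butyl (E)-4-(furan-3-yl)-2-methylbut-2-enoate | o1ccc(C/C=C(\C)C(=O)OC(C)(C)C)c1 | intermediate
6 | propiolic acid | C#CC(=O)O | starting material
7 | (S)-4-benzyl-1,3-oxazolidin-2-one | O=C1OC[C@H](Cc2ccccc2)N1 | starting material
8 | (S)-4-benzyl-3-propioloyl-1,3-oxazolidin-2-one | C#CC(=O)N1[C@@H](Cc2ccccc2)COC1=O | intermediate
9 | (1R,4R)-7-oxanorbornadiene imide | O=C(N1[C@@H](Cc2ccccc2)COC1=O)C3=C[C@H]4O[C@@H]3C=C4C/C=C(\C)C(=O)OC(C)(C)C | intermediate
10 | (E)-hept-1-enylboronic acid | CCCCC/C=C/B(O)O | starting material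
11 | (1R,2R)-imide dienol, OH cis to heptenyl | CCCCC/C=C/[C@@H]1C(C(=O)N2[C@@H](Cc3ccccc3)COC2=O)=CC=C(C/C=C(\C)C(=O)OC(C)(C)C)[C@@H]1O | intermediate
12 | (1R,2R)-dienediol | CCCCC/C=C/[C@@H]1C(CO)=CC=C(C/C=C(\C)C(=O)OC(C)(C)C)[C@@H]1O | intermediate
13 | (1R,2R)-TBS dienol | CCCCC/C=C/[C@@H]1C(CO[Si](C)(C)C(C)(C)C)=CC=C(C/C=C(\C)C(=O)OC(C)(C)C)[C@@H]1O | intermediate
14 | (1R,2S,3S,6R)-3,6-endoperoxide, O–O bridge on the face opposite to OH and heptenyl | CCCCC/C=C/[C@@H]1[C@]2(CO[Si](C)(C)C(C)(C)C)C=C[C@@](C/C=C(\C)C(=O)OC(C)(C)C)(OO2)[C@@H]1O | intermediate (not isolated)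
15 | (1R,2S,3S,4S,5R,6S)-syn-bis-epoxide alcohol | CCCCC/C=C/[C@@H]1[C@@]2(CO[Si](C)(C)C(C)(C)C)O[C@H]2[C@H]3O[C@@]3(C/C=C(\C)C(=O)OC(C)(C)C)[C@@H]1O | intermediate
16 | (2R,3S,4S,5R,6R)-keto bis-epoxide | CCCCC/C=C/[C@@H]1[C@@]2(CO[Si](C)(C)C(C)(C)C)O[C@H]2[C@H]3O[C@@]3(C/C=C(\C)C(=O)OC(C)(C)C)C1=O | intermediate (not isolated)
17 | (4R,5R,6R)-TBS ether tert-butyl ester of the target | CCCCC/C=C/C1=C(CO[Si](C)(C)C(C)(C)C)[C@@H](O)[C@H]2O[C@@]2(C/C=C(\C)C(=O)OC(C)(C)C)C1=O | intermediate
18 | target CNP0332048.1 (4R,5R,6R in core numbering) | CCCCC/C=C/C1=C(CO)[C@@H](O)[C@H]2O[C@@]2(C/C=C(\C)C(=O)O)C1=O | target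

**Totals**
- Total steps: 10.
- Longest linear sequence: 9 (steps 1, 2, 4, 5, 6, 7, 8, 9, 10).

**Steps most likely to fail**

Step 4. Risks are furan/alkyne reactivity, acid-induced aromatisation of the adduct, and modest face or orientation control. The fallback sets out from 5 and uses an alkene as a propynal surrogate under catalyst control. Reaction with 2-bromoacrolein, using 10 mol % of the B-butyl oxazaborolidinone made from N-tosyl-(S)-tryptophan (CH2Cl2, −78 °C), gives bromo aldehyde F1. DBU removes HBr to give oxanorbornadiene carbaldehyde F2. The rhodium alkenylation with 10 then opens F2 to dienal F3. NaBH4/CeCl3 reduces F3 to 12, where the route is rejoined.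

Step 5. The enolate may be protonated faster than it expels the bridge oxygen, or 11 may lose water in the aqueous medium. The fallback sets out from 9 and separates the two events. The rhodium addition is run to the intact oxa-bridged conjugate adduct F4 (heptenyl exo, imide endo), which is stable and can be purified. The bridge is then cut by a classical amide-base β-elimination (LiHMDS, THF, −78 °C, cold buffered quench). This returns to the route at 11.

Step 8. The tertiary alkoxyl radicals could undergo β-scission, expelling the allylic side chain or CH2OTBS, and some facial leakage is possible.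

**Further compounds**
F1 | step 4 | (1R,2R,4R)-2-bromo-5-(tBu side chain)-7-oxabicyclo[2.2.1]hept-5-ene-2-carbaldehyde (CHO exo) | O=C[C@@]1(Br)C[C@H]2O[C@@H]1C=C2C/C=C(\C)C(=O)OC(C)(C)C
F2 | step 4 | (1R,4R)-5-(tBu side chain)-7-oxabicyclo[2.2.1]hepta-2,5-diene-2-carbaldehyde | O=CC1=C[C@H]2O[C@@H]1C=C2C/C=C(\C)C(=O)OC(C)(C)C
F3 | step 4 | (5R,6R)-5-hydroxy-6-[(E)-hept-1-enyl]-4-(tBu side chain)cyclohexa-1,3-diene-1-carbaldehyde | CCCCC/C=C/[C@@H]1C(C=O)=CC=C(C/C=C(\C)C(=O)OC(C)(C)C)[C@@H]1O
F4 | step 5 | oxa-bridged conjugate adduct of 9 (heptenyl exo, imide endo) | CCCCC/C=C/[C@@H]1[C@@H](C(=O)N3[C@@H](Cc4ccccc4)COC3=O)[C@@H]2O[C@H]1C(C/C=C(\C)C(=O)OC(C)(C)C)=C2
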